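**Plan**

- Retrosynthesis: after removal of three triisopropylsilyl ethers, the pyranone ring (ring C) is cut at O1–C2 and at C4–C4a. This gives the ring A phenol 6 and the (S)-α-aryl-β-propiolactone 25, in which C2–C3–C4 is stored as a strained temporary ring at the acid oxidation level.
- The lactone is traced back through a 3-hydroxy-2-arylpropanoic acid and an auxiliary-bound arylacetic acid to 3-bromo-4,5-dihydroxybenzaldehyde. Both prenyl groups are cut at their aryl–CH2 bonds (aryl bromide for ring B, phloroglucinol for ring A).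
- Forward: the ring A fragment is made in steps 1–3 and the ring B fragment in steps 4–12. The two are joined in step 13, where ring C, the only ring made, arises. Desilylation ends the route.
- Enabling feature: in ring A the ether oxygen O1 lies para to the prenyl-bearing C6, on the local symmetry axis of the 2-prenylphloroglucinol nucleus, so its two ortho carbons are equivalent. O1/C4a form a 1,3-dinucleophile matched to the 1,3-dielectrophile C2/C4 that flanks the stereocentre C3.
- Stereochemistry: C3 (S) is set in step 9 by the (R)-4-benzyloxazolidinone auxiliary through face-selective hydroxymethylation of the Z titanium enolate. It is carried unchanged, and no later step uses a base strong enough to enolize it.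

Key step: step 13

Remark: read from the SMILES, the single stereocentre (C3 of the chromanone) is S, with priorities C4 > C2 > aryl > H; TIPS = triisopropylsilyl, prenyl = 3-methylbut-2-en-1-yl.

**Route**

Step 1
Reactants: 1 benzene-1,3,5-triol (phloroglucinol); 2 1-bromo-3-methylbut-2-ene (prenyl bromide)
Product: 3 2-prenylbenzene-1,3,5-triol
Conditions: 2 (0.8 equiv), 10% aq. KOH, 0 °C → rt
Reagents that add atoms: prenyl bromide (2), CC(C)=CCBr
Why: C-alkylation of the ambident phloroglucinolate, which reacts at carbon in water; the threefold symmetry of 1 allows only one mono-prenyl product, and the halide is the limiting reagent to hold back further prenylation.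

Step 2
Reactants: 3 2-prenylbenzene-1,3,5-triol; 4 chlorotriisopropylsilane
Product: 5 2-prenyl-1,3,5-tris(triisopropylsilyloxy)benzene
Conditions: 4 (3.6 equiv), imidazole, DMAP (cat.), DMF, 50 °C
Reagents that add atoms: chlorotriisopropylsilane (4), CC(C)[Si](Cl)(C(C)C)C(C)C
Why: exhaustive silylation of the phenols with a silyl chloride and imidazole; the bulky silyl ethers later keep the two oxygens that flank the prenyl group from cyclizing onto it and should survive phenoxide and acid.

Step 3
Reactants: 5 2-prenyl-1,3,5-tris(triisopropylsilyloxy)benzene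
Product: 6 4-prenyl-3,5-bis(triisopropylsilyloxy)phenol
Conditions: Bu4NF (1.0 equiv), THF, −78 → −40 °C; aq. NH4Cl
Reagents that add atoms: none
Why: fluoride-mediated desilylation under kinetic control; the silyl ether para to the prenyl group has two ring hydrogens as neighbours, whereas the other two each have the prenyl methylene ortho to them, so one equivalent of fluoride at low temperature should unmask mainly the unique oxygen.

Step 4
Reactants: 7 3-bromo-4,5-dihydroxybenzaldehyde; 8 iodomethane
Product: 9 3-bromo-5-hydroxy-4-methoxybenzaldehyde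
Conditions: MeI (1.05 equiv), Li2CO3 (1.1 equiv), DMF, 45 °C
Reagents that add atoms: iodomethane (8), CI
Why: Williamson etherification of the mono-phenoxide; the hydroxyl para to the formyl group and ortho to bromine is the more acidic one, so a weak base and one equivalent of MeI should methylate it selectively.

Step 5
Reactants: 9 3-bromo-5-hydroxy-4-methoxybenzaldehyde; 4 chlorotriisopropylsilane
Product: 10 3-bromo-4-methoxy-5-(triisopropylsilyloxy)benzaldehyde
Conditions: 4, imidazole, DMF, rt
Reagents that add atoms: chlorotriisopropylsilane (4), CC(C)[Si](Cl)(C(C)C)C(C)C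
Why: silylation of the remaining phenol, which must not compete as a nucleophile in step 13 and is removed together with the ring A silyl groups at the end.

Step 6
Reactants: 10 3-bromo-4-methoxy-5-(triisopropylsilyloxy)benzaldehyde; 11 (methoxymethyl)triphenylphosphonium chloride
Product: 13 2-[3-bromo-4-methoxy-5-(triisopropylsilyloxy)phenyl]acetaldehyde, via methyl enol ether 12 (not isolated)
Conditions: 11, KN(SiMe3)2, THF, 0 °C → rt; then 2 M aq. HCl, THF, rt
Reagents that add atoms: (methoxymethyl)triphenylphosphonium chloride (11), COC[P+](c1ccccc1)(c1ccccc1)c1ccccc1.[Cl-]; water, O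
Why: Wittig one-carbon homologation with the methoxymethylene ylide, followed by acid hydrolysis of the enol ether (E/Z mixture, no consequence) to the arylacetaldehyde, which is used crude.

Step 7
Reactants: 13 2-[3-bromo-4-methoxy-5-(triisopropylsilyloxy)phenyl]acetaldehyde
Product: 14 2-[3-bromo-4-methoxy-5-(triisopropylsilyloxy)phenyl]acetic acid
Conditions: NaClO2, NaH2PO4, 2-methylbut-2-ene, t-BuOH/H2O, 0 °C → rt
Reagents that add atoms: sodium chlorite, [Na+].[O-]Cl=O
Why: Pinnick oxidation; chlorite oxidizes the aldehyde without touching the aryl bromide or the silyl ether, and the alkene scavenges the hypochlorous acid formed.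

Step 8
Reactants: 14 2-[3-bromo-4-methoxy-5-(triisopropylsilyloxy)phenyl]acetic acid; 15 (R)-4-benzyl-1,3-oxazolidin-2-one
Product: 17 (R)-4-benzyl-3-{2-[3-bromo-4-methoxy-5-(triisopropylsilyloxy)phenyl]acetyl}-1,3-oxazolidin-2-one, via mixed pivalic anhydride 16 (not isolated)
Conditions: t-BuCOCl, Et3N, THF, −20 °C; then LiCl, 15, −20 °C → rt
Reagents that add atoms: (R)-4-benzyl-1,3-oxazolidin-2-one (15), O=C1N[C@H](Cc2ccccc2)CO1
Why: N-acylation of the oxazolidinone through the mixed pivalic anhydride with LiCl activation, which avoids strong base on the enolizable arylacetyl unit.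

Step 9
Reactants: 17 (R)-4-benzyl-3-{2-[3-bromo-4-methoxy-5-(triisopropylsilyloxy)phenyl]acetyl}-1,3-oxazolidin-2-one; 18 1,3,5-trioxane
Product: 20 (R)-4-benzyl-3-{(2S)-2-[3-bromo-4-methoxy-5-(triisopropylsilyloxy)phenyl]-3-hydroxypropanoyl}-1,3-oxazolidin-2-one, via trichlorotitanium Z-enolate 19 (not isolated)
Conditions: TiCl4, i-Pr2NEt, CH2Cl2, 0 °C; then 18, TiCl4, 0 °C
Reagents that add atoms: 1,3,5-trioxane (18), C1OCOCO1
Why: Evans-type asymmetric hydroxymethylation; soft enolization gives the chelated Z titanium enolate, the benzyl group of the (R)-auxiliary shields one face, and TiCl4-activated formaldehyde adds to the open face to set C3 as S. The aryl bromide is kept through this step because a prenyl alkene would be open to a Prins reaction with the activated formaldehyde.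

Step 10
Reactants: 20 (R)-4-benzyl-3-{(2S)-2-[3-bromo-4-methoxy-5-(triisopropylsilyloxy)phenyl]-3-hydroxypropanoyl}-1,3-oxazolidin-2-one; 21 tributyl(3-methylbut-2-en-1-yl)stannane
Product: 22 (R)-4-benzyl-3-{(2S)-3-hydroxy-2-[4-methoxy-3-prenyl-5-(triisopropylsilyloxy)phenyl]propanoyl}-1,3-oxazolidin-2-one
Conditions: 21, Pd(PPh3)4 (zerovalent palladium, cat.), DMF, 90 °C
Reagents that add atoms: tributyl(3-methylbut-2-en-1-yl)stannane (21), CCCC[Sn](CCCC)(CCCC)CC=C(C)C
Why: Stille cross-coupling of the aryl bromide under neutral conditions that leave the enolizable α-aryl stereocentre alone; transfer of the allyl group from its tin-bearing carbon should give the linear prenyl arene.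

Step 11
Reactants: 22 (R)-4-benzyl-3-{(2S)-3-hydroxy-2-[4-methoxy-3-prenyl-5-(triisopropylsilyloxy)phenyl]propanoyl}-1,3-oxazolidin-2-one
Product: 24 (2S)-3-hydroxy-2-[4-methoxy-3-prenyl-5-(triisopropylsilyloxy)phenyl]propanoic acid, via peroxy acid 23 (not isolated)
Conditions: LiOH, 30% H2O2, THF/H2O, 0 °C; then aq. Na2SO3; HCl to pH 3
Reagents that add atoms: hydrogen peroxide, OO
Why: hydroperoxide cleavage of the imide; the hydroperoxide anion attacks the exocyclic carbonyl, at 0 °C the α-aryl centre should not epimerize, and the trisubstituted alkene is inert to alkaline peroxide.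

Step 12
Reactants: 24 (2S)-3-hydroxy-2-[4-methoxy-3-prenyl-5-(triisopropylsilyloxy)phenyl]propanoic acid
Product: 25 (3S)-3-[4-methoxy-3-prenyl-5-(triisopropylsilyloxy)phenyl]oxetan-2-one
Conditions: PPh3, DIAD, THF, −78 °C → rt
Reagents that add atoms: none
Why: Mitsunobu lactonization by hydroxyl-group activation; the carboxylate displaces the oxyphosphonium group at the primary carbon (4-exo-tet), so the stereocentre takes no part and stays S.

Step 13
Reactants: 6 4-prenyl-3,5-bis(triisopropylsilyloxy)phenol; 25 (3S)-3-[4-methoxy-3-prenyl-5-(triisopropylsilyloxy)phenyl]oxetan-2-one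
Product: 29 (3S)-3-[4-methoxy-3-prenyl-5-(triisopropylsilyloxy)phenyl]-6-prenyl-5,7-bis(triisopropylsilyloxy)chroman-4-one, via potassium phenoxide 26 (not isolated), via potassium carboxylate 27 (not isolated), via mixed trifluoroacetic anhydride 28 (not isolated)
Conditions: 6 (1.1 equiv), KOt-Bu (1.0 equiv), t-BuOH/THF, rt; then 25, rt → 40 °C; evaporation (toluene azeotrope); then (CF3CO)2O, CH2Cl2, −10 → 0 °C
Reagents that add atoms: none
Why: The potassium phenoxide 26 attacks the CH2 carbon of the oxetan-2-one in an SN2 ring opening with alkyl–oxygen cleavage, driven by release of the four-membered ring strain, which forms the aryl ether bond O1–C2 and leaves the carboxylate 27 without touching the stereocentre; (CF3CO)2O then turns 27 into the mixed anhydride 28, which acylates the trioxygenated ring intramolecularly (Friedel–Crafts acylation) to form C4–C4a. The closest known reaction types are the opening of β-propiolactones by phenoxides to 3-aryloxypropanoic acids and the cyclodehydration of such acids to chroman-4-ones. The pyranone ring (ring C) closes in the acylation stage by 6-exo-trig attack of the arene carbon on the acyl carbon, the lactone opening being intermolecular. No stereocentre is created: C3 is the lactone stereocentre from step 9, both new bonds are made at its two neighbours, and its descriptor stays S because the priority order acyl carbon > CH2O > aryl > H does not change. The step needs alkyl–oxygen rather than acyl–oxygen cleavage and no enolization, which should be secured because addition at the carbonyl only gives an aryl ester alkoxide that can close back to the lactone, the lactone ring resists β-elimination and enolization, and the hydrogen-bonded phenoxide in tert-butanol is a weak base. It also needs a single regioisomer, which follows because the reacting oxygen lies para to the prenyl-bearing carbon so that both ortho carbons are equivalent and only the 6-prenyl chromanone can form, while the silyl ethers keep the flanking oxygens from adding to the prenyl group in acid.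

Step 14
Reactants: 29 (3S)-3-[4-methoxy-3-prenyl-5-(triisopropylsilyloxy)phenyl]-6-prenyl-5,7-bis(triisopropylsilyloxy)chroman-4-one
Product: 30 (3S)-5,7-dihydroxy-3-(3-hydroxy-4-methoxy-5-prenylphenyl)-6-prenylchroman-4-one
Conditions: HF·pyridine, pyridine, THF, 0 °C → rt
Reagents that add atoms: none
Why: fluoride-mediated cleavage of the three aryl silyl ethers under weakly acidic, non-basic conditions, chosen because C3 is benzylic and α to the ketone and would epimerize under base; the prenyl groups should tolerate buffered HF.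

**Compound list**

1 | benzene-1,3,5-triol (phloroglucinol) | Oc1cc(O)cc(O)c1 | starting material
2 | 1-bromo-3-methylbut-2-ene (prenyl bromide) | CC(C)=CCBr | starting material
3 | 2-prenylbenzene-1,3,5-triol | CC(C)=CCc1c(O)cc(O)cc1O | intermediate
4 | chlorotriisopropylsilane | CC(C)[Si](Cl)(C(C)C)C(C)C | starting material
5 | 2-prenyl-1,3,5-tris(triisopropylsilyloxy)benzene | CC(C)=CCc1c(O[Si](C(C)C)(C(C)C)C(C)C)cc(O[Si](C(C)C)(C(C)C)C(C)C)cc1O[Si](C(C)C)(C(C)C)C(C)C | intermediate
6 | 4-prenyl-3,5-bis(triisopropylsilyloxy)phenol | CC(C)=CCc1c(O[Si](C(C)C)(C(C)C)C(C)C)cc(O)cc1O[Si](C(C)C)(C(C)C)C(C)C | intermediate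
7 | 3-bromo-4,5-dihydroxybenzaldehyde | O=Cc1cc(O)c(O)c(Br)c1 | starting material
8 | iodomethane | CI | starting material
9 | 3-bromo-5-hydroxy-4-methoxybenzaldehyde | COc1c(O)cc(C=O)cc1Br | intermediate
10 | 3-bromo-4-methoxy-5-(triisopropylsilyloxy)benzaldehyde | COc1c(O[Si](C(C)C)(C(C)C)C(C)C)cc(C=O)cc1Br | intermediate
11 | (methoxymethyl)triphenylphosphonium chloride | COC[P+](c1ccccc1)(c1ccccc1)c1ccccc1.[Cl-] | starting material
12 | methyl enol ether, 1-bromo-2-methoxy-5-(2-methoxyvinyl)-3-(triisopropylsilyloxy)benzene, E/Z mixture | COC=Cc1cc(Br)c(OC)c(O[Si](C(C)C)(C(C)C)C(C)C)c1 | intermediate (not isolated)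
13 | 2-[3-bromo-4-methoxy-5-(triisopropylsilyloxy)phenyl]acetaldehyde | O=CCc1cc(Br)c(OC)c(O[Si](C(C)C)(C(C)C)C(C)C)c1 | intermediate
14 | 2-[3-bromo-4-methoxy-5-(triisopropylsilyloxy)phenyl]acetic acid | OC(=O)Cc1cc(Br)c(OC)c(O[Si](C(C)C)(C(C)C)C(C)C)c1 | intermediate
15 | (R)-4-benzyl-1,3-oxazolidin-2-one | O=C1N[C@H](Cc2ccccc2)CO1 | starting material
16 | mixed pivalic anhydride of 14 | CC(C)(C)C(=O)OC(=O)Cc1cc(Br)c(OC)c(O[Si](C(C)C)(C(C)C)C(C)C)c1 | intermediate (not isolated)
17 | (R)-4-benzyl-3-{2-[3-bromo-4-methoxy-5-(triisopropylsilyloxy)phenyl]acetyl}-1,3-oxazolidin-2-one | O=C(Cc1cc(Br)c(OC)c(O[Si](C(C)C)(C(C)C)C(C)C)c1)N1[C@H](Cc2ccccc2)COC1=O | intermediate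
18 | 1,3,5-trioxane | C1OCOCO1 | starting material
19 | trichlorotitanium Z-enolate of 17 | Cl[Ti](Cl)(Cl)O/C(=C\c1cc(Br)c(OC)c(O[Si](C(C)C)(C(C)C)C(C)C)c1)N1[C@H](Cc2ccccc2)COC1=O | intermediate (not isolated)
20 | (R)-4-benzyl-3-{(2S)-2-[3-bromo-4-methoxy-5-(triisopropylsilyloxy)phenyl]-3-hydroxypropanoyl}-1,3-oxazolidin-2-one | OC[C@H](c1cc(Br)c(OC)c(O[Si](C(C)C)(C(C)C)C(C)C)c1)C(=O)N1[C@H](Cc2ccccc2)COC1=O | intermediate
21 | tributyl(3-methylbut-2-en-1-yl)stannane | CCCC[Sn](CCCC)(CCCC)CC=C(C)C | starting material
22 | (R)-4-benzyl-3-{(2S)-3-hydroxy-2-[4-methoxy-3-prenyl-5-(triisopropylsilyloxy)phenyl]propanoyl}-1,3-oxazolidin-2-one | OC[C@H](c1cc(CC=C(C)C)c(OC)c(O[Si](C(C)C)(C(C)C)C(C)C)c1)C(=O)N1[C@H](Cc2ccccc2)COC1=O | intermediate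
23 | (2S)-3-hydroxy-2-[4-methoxy-3-prenyl-5-(triisopropylsilyloxy)phenyl]propaneperoxoic acid | OC[C@H](c1cc(CC=C(C)C)c(OC)c(O[Si](C(C)C)(C(C)C)C(C)C)c1)C(=O)OO | intermediate (not isolated)
24 | (2S)-3-hydroxy-2-[4-methoxy-3-prenyl-5-(triisopropylsilyloxy)phenyl]propanoic acid | OC[C@H](c1cc(CC=C(C)C)c(OC)c(O[Si](C(C)C)(C(C)C)C(C)C)c1)C(O)=O | intermediate
25 | (3S)-3-[4-methoxy-3-prenyl-5-(triisopropylsilyloxy)phenyl]oxetan-2-one | O=C1OC[C@@H]1c1cc(CC=C(C)C)c(OC)c(O[Si](C(C)C)(C(C)C)C(C)C)c1 | intermediate
26 | potassium 4-prenyl-3,5-bis(triisopropylsilyloxy)phenoxide | [K+].[O-]c1cc(O[Si](C(C)C)(C(C)C)C(C)C)c(CC=C(C)C)c(O[Si](C(C)C)(C(C)C)C(C)C)c1 | intermediate (not isolated)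
27 | potassium (2S)-2-[4-methoxy-3-prenyl-5-(triisopropylsilyloxy)phenyl]-3-[4-prenyl-3,5-bis(triisopropylsilyloxy)phenoxy]propanoate | [K+].[O-]C(=O)[C@H](COc1cc(O[Si](C(C)C)(C(C)C)C(C)C)c(CC=C(C)C)c(O[Si](C(C)C)(C(C)C)C(C)C)c1)c1cc(CC=C(C)C)c(OC)c(O[Si](C(C)C)(C(C)C)C(C)C)c1 | intermediate (not isolated)
28 | mixed trifluoroacetic anhydride of the acid of 27 | FC(F)(F)C(=O)OC(=O)[C@H](COc1cc(O[Si](C(C)C)(C(C)C)C(C)C)c(CC=C(C)C)c(O[Si](C(C)C)(C(C)C)C(C)C)c1)c1cc(CC=C(C)C)c(OC)c(O[Si](C(C)C)(C(C)C)C(C)C)c1 | intermediate (not isolated)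
29 | (3S)-3-[4-methoxy-3-prenyl-5-(triisopropylsilyloxy)phenyl]-6-prenyl-5,7-bis(triisopropylsilyloxy)chroman-4-one | COc1c(O[Si](C(C)C)(C(C)C)C(C)C)cc([C@H]2COc3cc(O[Si](C(C)C)(C(C)C)C(C)C)c(CC=C(C)C)c(O[Si](C(C)C)(C(C)C)C(C)C)c3C2=O)cc1CC=C(C)C | intermediate
30 | (3S)-5,7-dihydroxy-3-(3-hydroxy-4-methoxy-5-prenylphenyl)-6-prenylchroman-4-one | COc1c(O)cc([C@H]2COc3cc(O)c(CC=C(C)C)c(O)c3C2=O)cc1CC=C(C)C | target

**Step count and risks**

Total steps: 14. Longest linear sequence: 11 steps (steps 4 to 14, from 7); the ring A branch (steps 1 to 3) joins at step 13.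

Steps most likely to fail:

1. Step 13. The configuration at C3 may erode through enolization of the lactone by the phenoxide, through attack at the acyl carbon followed by retro-aldol loss of formaldehyde, or through acid-promoted enolization of the mixed anhydride or of the product. The fallback resets the stereocentre after the ring is made; it sets out from 29 obtained with lowered enantiomeric purity and returns to 29. Soft enolization (Me3SiOTf, Et3N, CH2Cl2, −20 °C) should give the trimethylsilyl enol ether of 29 F1. Catalytic enantioselective protonation of F1 with a chiral BINOL-derived N-triflyl thiophosphoramide and phenol as the stoichiometric proton source (toluene, low temperature, catalyst enantiomer chosen to deliver S) should then return 29 with C3 set by the catalyst. This is the known enantioselective protonation of silyl enol ethers of 2-aryl cyclic ketones.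

2. Step 3. Site selectivity between the three silyl ethers may be poor, and silyl groups may scramble between phenoxides. The fallback fixes the regiochemistry by construction through directed ortho-metalation; it sets out from 1 and returns at 6. Statistical mono-silylation of 1 (t-BuMe2SiCl, imidazole, DMF) gives 5-(tert-butyldimethylsilyloxy)benzene-1,3-diol F2, and MOMCl with i-Pr2NEt gives its bis(methoxymethyl) ether F3. n-BuLi (THF, 0 °C) removes the proton between the two methoxymethoxy groups to give the aryllithium F4, which after transmetalation with CuI (copper iodide, monovalent copper) is alkylated by 2 to the prenyl arene F5. ZnBr2 with n-PrSH (CH2Cl2, 0 °C) removes both methoxymethyl groups to give 5-(tert-butyldimethylsilyloxy)-2-prenylbenzene-1,3-diol F6, and 4 with imidazole gives the mixed silyl ether F7. K2CO3 in MeOH should then cleave the unhindered tert-butyldimethylsilyl ether in preference to the two hindered triisopropylsilyl ethers and give 6.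

3. Step 12. Decarboxylative fragmentation of the oxyphosphonium carboxylate to the styrene, or oligomerization of the lactone, may compete with the SN2 closure. The fallback closes the ring by forming the other C–O bond; it sets out from 24 and returns at 25. Carboxyl-group activation with benzenesulfonyl chloride in pyridine at −20 °C gives the mixed carboxylic sulfonic anhydride F8, whose primary hydroxyl attacks the acyl carbon (4-exo-trig) to give 25. In this mode there is no leaving group on the CH2 carbon, so the fragmentation path is closed; the low temperature is needed to keep the activated α-aryl acid from forming a ketene.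

Further compounds
F1 | step 13 | trimethylsilyl enol ether of 29, trimethyl{[3-aryl-6-prenyl-5,7-bis(triisopropylsilyloxy)-2H-chromen-4-yl]oxy}silane | COc1c(O[Si](C(C)C)(C(C)C)C(C)C)cc(C2=C(O[Si](C)(C)C)c3c(O[Si](C(C)C)(C(C)C)C(C)C)c(CC=C(C)C)c(O[Si](C(C)C)(C(C)C)C(C)C)cc3OC2)cc1CC=C(C)C
F2 | step 3 | 5-(tert-butyldimethylsilyloxy)benzene-1,3-diol | CC(C)(C)[Si](C)(C)Oc1cc(O)cc(O)c1
F3 | step 3 | [3,5-bis(methoxymethoxy)phenoxy](tert-butyl)dimethylsilane | COCOc1cc(OCOC)cc(O[Si](C)(C)C(C)(C)C)c1
F4 | step 3 | [4-(tert-butyldimethylsilyloxy)-2,6-bis(methoxymethoxy)phenyl]lithium | [Li]c1c(OCOC)cc(O[Si](C)(C)C(C)(C)C)cc1OCOC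
F5 | step 3 | [3,5-bis(methoxymethoxy)-4-prenylphenoxy](tert-butyl)dimethylsilane | COCOc1cc(O[Si](C)(C)C(C)(C)C)cc(OCOC)c1CC=C(C)C
F6 | step 3 | 5-(tert-butyldimethylsilyloxy)-2-prenylbenzene-1,3-diol | CC(C)=CCc1c(O)cc(O[Si](C)(C)C(C)(C)C)cc1O
F7 | step 3 | 5-(tert-butyldimethylsilyloxy)-2-prenyl-1,3-bis(triisopropylsilyloxy)benzene | CC(C)=CCc1c(O[Si](C(C)C)(C(C)C)C(C)C)cc(O[Si](C)(C)C(C)(C)C)cc1O[Si](C(C)C)(C(C)C)C(C)C
F8 | step 12 | mixed anhydride of 24 with benzenesulfonic acid | OC[C@H](c1cc(CC=C(C)C)c(OC)c(O[Si](C(C)C)(C(C)C)C(C)C)c1)C(=O)OS(=O)(=O)c1ccccc1
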